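(The numbers were drawn at random within sensible limits; no experiment stands behind them.)

You have a neighbour flask charged with 0.40 M of starting material, and for it and for this flask the first question is the same: how much gas has the starting material really seen?

starting material 0.10 M; gas phase 4.1 mM (held); protic impurity 0.0200 M; time 20 h

    starting material + dissolved gas → target (k1 = 47.2 M⁻¹ h⁻¹)
    dissolved gas + target → over-reacted product (k2 = 16.8 M⁻¹ h⁻¹)
    target ⇌ isomer of the product (K3 = 0.12, k3 = 0.140 h⁻¹)
    dissolved gas → decomposed reagent (k4 = 0.103 h⁻¹)
    gas phase ⇌ dissolved gas, rate k5*(csat - [dissolved gas]) (k5 = 10.9 h⁻¹, csat = 4.1 mM)
    dissolved gas + protic impurity → quenched reagent (k6 = 9.82 M⁻¹ h⁻¹)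

- at the start none of the gas is dissolved
- run time (flask): 20 h

- how much target there is at 20 h, in percent of the starting material charged
- the change that raises the amount of target at 20 h, in percent of the starting material charged most ("none" if none brings more than 2 percentage points) (elm / ash / none)
- amount of target at 20 h, in percent of the starting material charged, after ash

- elm: doubling the transfer coefficient of step 5, all else as stated
- ash: doubling the saturation concentration of gas phase, all else as stated

Start with a saturated solution. The starting material then decays pseudo-first-order at 0.194 h⁻¹, so its logarithm falls by 3.87 over 20 h. But this flask is not saturated. Transfer runs at 10.9 h⁻¹, while the charged starting material drains dissolved gas at 4.72 h⁻¹.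

That drain fades as starting material goes, so take half of it. Add decomposition and quenching, 0.299 h⁻¹ together. Let f be transfer over transfer plus these drains, an estimate of the mean dissolved level as a fraction of saturation: 80.4%.

You may object that target takes gas too. Yet even the whole charge as target drains 1.68 h⁻¹, less than the 2.36 h⁻¹ allowed. So keep f as an estimate, and the saturated figure shrinks to the gas clock n, the number of e-foldings of starting material over the run: 3.11.

Does the isomer spoil this? The relaxation half-life of target and isomer, 0.530 h, is short against 20 h, so target stays near a share 89.3% of the pair. Over-reaction therefore runs, relative to the first step, at a selectivity factor of 0.318. The pair peaks at a clock of 1.68, and this flask reads more than that. Its target comes to 42.9%.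

Elm lifts the clock to 3.45, giving 39.6%. Ash doubles the clock and gives 17.9%. The objection here is that the drain fades sooner after ash, so the f used there is too low and this figure reads high. That pushes ash further past the peak, which its clock already exceeds. Best change: none.

The forecast said 42.1%, none and 14.8%, its ash figure lying below yours, and gave as its ground: “Both changes over-react the target, so neither helps”.

The flask gives 42.2%, none as the best change, and 15.0% after ash. Starting material left in it at 20.0 h is 4.25%, and the clock gives 4.46%. For the neighbour flask, the estimate of f comes to 52.8%, so its clock reads 2.04, and the same expression gives 51.4% target. That neighbour flask ends with 51.9% target.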